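The earlier runs and the new flask are calculated for an exercise; scatter was added.

| flask | E | G | X | remark | time |
|---|---|---|---|---|---|
| south | 0.10 M | 0.38 M | 0.12 M | run made earlier |  |
| east | 0.20 M | 0.25 M | 0.12 M | run made earlier |  |
| winter | 0.10 M | 0.250 M | 0.120 M |  | 3.0 min |
| dawn | 0.10 M | 0.250 M | 0.180 M |  | 3.0 min |
| summer | 0.10 M | 0.250 M | 0.270 M |  | 3.0 min |

| run | time / s | E / % | J / % |
|---|---|---|---|
| south | 10.0 | 93 | 7 |
| south | 12.0 | 93 | 7 |
| south | 20.0 | 89 | 13 |
| south | 25.0 | 83 | 16 |
| south | 40.0 | 77 | 23 |
| south | 60.0 | 70 | 31 |
| east | 10.0 | 96 | 3 |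
| east | 20.0 | 93 | 9 |
| east | 25.0 | 91 | 10 |
| east | 40.0 | 84 | 17 |
| east | 50.0 | 80 | 17 |
| east | 60.0 | 75 | 23 |

(scatter of a reading: 1.5 percentage points)

- the analysis behind the earlier runs scatters by 1.5 percentage points, standard deviation
- no earlier run changes the charge of X; that part of a forecast is a guess

1. part of the E that has reacted at the end, winter
2. part of the E that has reacted at the end, dawn
3. part of the E that has reacted at the end, summer
4. what raising the concentration of X from its lowest to its highest value here does to the part of the E that has reacted (changes below 5 percentage points count as none) (it falls / no change / it rises)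

**Ratio first.** G stands to E at 2.50 in winter, so E is the limiting reagent. In the south run, E lost roughly matches J gained: that run ends at 70% E and 31% J, with a scatter of 1.5 percentage points on each reading. So take the rate as a constant times E times G, with G falling one for one with E.

**The clock.** With f the part of E reacted and r the ratio of G to E, integrating that rate gives f = r(e^θ − 1)/(r e^θ − 1). Turned round at the last J reading, it gives 0.0170 L mol⁻¹ s⁻¹ from south and 0.0193 L mol⁻¹ s⁻¹ from east. Take the mean, 0.0182 L mol⁻¹ s⁻¹, as a reading. Winter's clock θ is then 0.491, the rate constant times the excess of G over E times the time, and your own reckoning for winter is 51.4%.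

**The decision.** Both runs used X at 0.12 M, as winter does, so you commit to that figure for winter. The clock holds no X, and no run moves it, so for dawn and summer the same figure is a baseline and not a finding. Hold E, G and the time, step X to 0.180 M and 0.270 M, and read at 3.0 min, where you reckon about half the E gone in winter. A spread beyond 5 points says X enters the rate.

**The forecast.** Reasoning “A base usually promotes this kind of reaction”, it gives 49%, 60% and 71%, so it rises, and it parts from your flat baseline at dawn and summer.

**The result.** At a clock of 0.491 you reckoned 51.4%; winter gives 50.1%, dawn 50.4% and summer 50.6%. The change of 0.5 points is less than the 5 points that counts, so the answer is no change.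

    E + G → Q + J (k = 0.0180 L mol⁻¹ s⁻¹)
    G + Q ⇌ L, settled at all times (K = 720 L mol⁻¹)
    Q + X ⇌ Z, settled at all times (K = 6200 L mol⁻¹)

**The neighbour.** Now charge dawn with 0.17 M of E: the ratio falls to 1.47, and the clock comes to 0.262, shorter than dawn's 0.491. The formula gives 48.3%. That neighbouring flask gives 47.0%.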